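The runs were generated by integration from invented constants; scatter was added.

**Opening balance.** A catalyst charge as small as 2.00 mM has to carry 200 mM of starting material through the alpha recipe, and you keep your books on that starting material, the limiting reagent, because its charge is smaller than the 400 mM of partner. Each mole of it stands either as product or as still unturned.

| setting | alpha | epsilon | zeta | beta | theta |
|---|---|---|---|---|---|
| starting material | 200 mM | 400 mM | 200 mM | 200 mM | 200 mM |
| partner | 400 mM | 400 mM | 1200 mM | 400 mM | 400 mM |
| catalyst | 2.00 mM | 2.00 mM | 2.00 mM | 1.00 mM | 2.00 mM |
| time |  |  |  |  | 300 s |

| alpha run: time / s | alpha run: [product] / mM | epsilon run: time / s | epsilon run: [product] / mM | zeta run: time / s | zeta run: [product] / mM | beta run: time / s | beta run: [product] / mM |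
|---|---|---|---|---|---|---|---|
| 4.0 | 5.2 | 4.0 | 2.0 | 4.0 | 14.7 | 4.0 | 3.5 |
| 8.9 | 10.9 | 8.9 | 13.5 | 8.9 | 26.9 | 8.9 | 3.4 |
| 20 | 24.8 | 20 | 24.8 | 20 | 64.6 | 20 | 14.9 |
| 44 | 46.0 | 44 | 53.8 | 44 | 123.9 | 44 | 21.7 |
| 99 | 92.6 | 99 | 106.9 | 99 | 197.4 | 99 | 49.1 |

(standard deviation of a reading: 2 mM)

* reaction order in [partner] at the outset, round the charge of the alpha run, defined at two percent of the starting material turned into product
* reaction order in [starting material] at the outset, round the charge of the alpha run, defined at two percent of the starting material turned into product (one fixed amount of product, the same in the runs compared)
* product in the theta run at 300 s, as a share of the starting material charged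

- Overall: starting material + partner -> product, with catalyst as catalyst.
- Constant volume, constant temperature.
- Readings of a species count what is bound in complexes too.
- An order is taken over about fifteen percent of the charge, up and down.

**Early entries.** The epsilon run, with twice the starting material of the alpha run, reads 106.9 mM at 99 s against 92.6 mM for alpha, a ratio of just 1.15. The beta run, with half the catalyst, reads 49.1 mM at that time. The zeta run, with 3.00 times the partner, reads 64.6 mM at 20 s against 24.8 mM for alpha. So you book the rate as following catalyst and partner, a pseudo-first-order fall of partner at fixed catalyst.

**Partner clock.** In the alpha run the partner has fallen from 400 mM to 307 mM by 99 s, and dividing that time by the logarithm of the fall gives 376 s. This is the partner clock, the time in which partner falls by a factor e at 2.00 mM of catalyst while the rate follows partner, and it is a reading that carries the scatter.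

**Closing entry.** The theta flask repeats the alpha charge, and on the clock its partner loses the full 200 mM by 261 s, which is earlier than the 300 s asked. But the zeta run, where the clock gives 133 mM at 44 s, reads 123.9 mM, a share of 93.5%. Carrying that shortfall over as a rough allowance, you enter 93.5% of the charge for theta.

**The forecast.** Made from these runs, it gives 0.9 in partner, 0.1 in starting material and 93% for theta, and it holds that the weak response to starting material “suggests the catalyst is nearly saturated with it”. Your own entry of 93.5% for theta, an estimate carried over from the zeta run, is higher than the forecast's.

**The flask.** The theta run gives 92.4%, with orders at the outset of 1.0 in partner and 0.24 in starting material, so the forecast's order in starting material is lower than the flask's, while its other two values stand within their margins.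

    catalyst + starting material ⇌ catalyst-substrate complex, settled at all times (36.40 L mol⁻¹)
    catalyst-substrate complex + partner → product + catalyst + by-product (2.410 L mol⁻¹ s⁻¹)
    2 starting material ⇌ idle substrate dimer, settled at all times (55.30 L mol⁻¹)

**Clock again.** The 185 mM of product in the theta run at 300 s is an amount the clock reaches by 233 s, so the theta run comes to that amount later than the clock. For the zeta run the clock puts product at half of the starting material charged by 32.7 s, and the zeta run came to that amount at 33.7 s.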